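## Retrosynthetic overview

1. Target ⇒ its C4 epimer (Mitsunobu inversion) ⇒ epoxyquinone (chelation-controlled ketone reduction). Hydride can only enter C4 on the face away from the oxirane, so C4 is set by reduce-then-invert.
2. Epoxyquinone ⇒ unprotected 2-(acetoxymethyl)-5-(1-hydroxyfarnesyl)-1,4-benzoquinone by hydroxyl-directed nucleophilic epoxidation. This is the key step: the oxirane is closed on the free quinone, as the pathway's epoxidase does, with the (1'S)-carbinol as the only control of site and face (no quinone monoketal, no chiral oxidant).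
3. Quinone ⇒ hydroquinone dimethyl ether (oxidative demethylation) ⇒ diol (lipase acetylation of the primary hydroxyl).
4. Diol ⇒ 4-(hydroxymethyl)-2,5-dimethoxyphenyl metal + (2E,6E)-farnesal (catalytic enantioselective aryl transfer sets C1').
5. Ring order: the six-membered carbocycle is bought as the arene (the polyketide-derived hydroquinone of the pathway); the oxirane is the only ring made (step 6).

Assumption: ring atoms are numbered C1 (ring ketone), C2 (bears CH2OAc), C3 (=CH), C4 (carbinol), C5 (quaternary oxirane carbon with the side chain), C6 (oxirane CH), side chain C1'–C12'; the same numbers are used for all precursors. The stereochemical rationales in steps 6–8 are reasoned from models, not from a precedent on this substrate.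

## Route

Step 1
Reactants: 1 4-bromo-2,5-dimethoxybenzaldehyde
Product: 2 (4-bromo-2,5-dimethoxyphenyl)methanol
Conditions: NaBH4, MeOH, 0 °C
Reagents that add atoms: none
Why: Borohydride reduction of an aromatic aldehyde, to which the aryl bromide and methyl ethers are inert; no stereocentre is formed.

Step 2
Reactants: 3 (2E,6E)-farnesol
Product: 4 (2E,6E)-farnesal
Conditions: MnO2, CH2Cl2, rt
Reagents that add atoms: none
Why: MnO2 allylic oxidation stops at the enal and leaves the 2E geometry and the two isolated trisubstituted alkenes untouched.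

Step 3
Reactants: 2 (4-bromo-2,5-dimethoxyphenyl)methanol; 4 (2E,6E)-farnesal
Product: 7 (1S,2E,6E)-1-[4-(hydroxymethyl)-2,5-dimethoxyphenyl]-3,7,11-trimethyldodeca-2,6,10-trien-1-ol, via dilithio aryl alkoxide 5 (not isolated), via aryltitanium triisopropoxide 6 (not isolated)
Conditions: nBuLi (1 equiv), then tBuLi (2 equiv), THF, −78 °C; TiCl(OiPr)3 (2 equiv), −78 → 0 °C; then 4, Ti(OiPr)4, (R)-3-(3,5-diphenylphenyl)-H8-BINOL (5 mol %), CH2Cl2, 0 °C
Reagents that add atoms: none
Why: Bromine–lithium exchange on the lithium alkoxide and transmetalation give an aryltitanium triisopropoxide that adds 1,2 to the enal under titanium H8-BINOLate catalysis (catalytic enantioselective aryl transfer), the (R)-ligand sending the aryl group to the Re face of the aldehyde and so setting C1' as S (the (S)-ligand is on hand should the sense be reversed for this pair).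

Step 4
Reactants: 7 (1S,2E,6E)-1-[4-(hydroxymethyl)-2,5-dimethoxyphenyl]-3,7,11-trimethyldodeca-2,6,10-trien-1-ol
Product: 8 {4-[(1S,2E,6E)-1-hydroxy-3,7,11-trimethyldodeca-2,6,10-trien-1-yl]-2,5-dimethoxyphenyl}methyl acetate
Conditions: Novozym 435 (immobilised Candida antarctica lipase B), vinyl acetate, MTBE, rt
Reagents that add atoms: vinyl acetate, C=COC(C)=O
Why: Lipase-catalysed transesterification acylates only the unhindered primary benzylic hydroxyl (the aryl/alkenyl carbinol is too bulky for the enzyme), leaving C1' untouched and masking the ring hydroxymethyl as the non-directing acetate needed in step 6.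

Step 5
Reactants: 8 {4-[(1S,2E,6E)-1-hydroxy-3,7,11-trimethyldodeca-2,6,10-trien-1-yl]-2,5-dimethoxyphenyl}methyl acetate
Product: 9 2-(acetoxymethyl)-5-[(1S,2E,6E)-1-hydroxy-3,7,11-trimethyldodeca-2,6,10-trien-1-yl]-1,4-benzoquinone
Conditions: (NH4)2Ce(NO3)6, MeCN–H2O (2:1), 0 °C, 15 min, dark
Reagents that add atoms: water, O
Why: Oxidative demethylation of a hydroquinone dimethyl ether by tetravalent cerium (water adds at the two methoxy-bearing carbons, methanol leaves) is fast enough at 0 °C to spare the acetate, the isolated alkenes and the carbinol, whose stereocentre is not involved.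

Step 6
Reactants: 9 2-(acetoxymethyl)-5-[(1S,2E,6E)-1-hydroxy-3,7,11-trimethyldodeca-2,6,10-trien-1-yl]-1,4-benzoquinone
Product: 11 (5S,6R)-2-(acetoxymethyl)-5,6-epoxy-5-[(1S,2E,6E)-1-hydroxy-3,7,11-trimethyldodeca-2,6,10-trien-1-yl]cyclohex-2-ene-1,4-dione, via peroxy enolate 10 (not isolated)
Conditions: tBuOOH (2.5 equiv), nBuLi (2.2 equiv), THF, −78 → −50 °C; AcOH quench at −78 °C
Reagents that add atoms: tert-butyl hydroperoxide, CC(C)(C)OO
Why: Hydroxyl-directed Weitz–Scheffer (nucleophilic) epoxidation, in which the lithium peroxide aggregated on the free 1'-hydroxyl is delivered to C6 of the double bond that carries the carbinol (the acetoxymethyl-bearing double bond has no such anchor) on the face where the carbinol oxygen lies in the low-strain rotamer (1'-H eclipsing the C4 carbonyl, alkenyl chain on the other face), and closure of peroxy enolate 10 with loss of tBuOLi gives the cis-fused oxirane with the C5/C6 configuration of the target, mirroring the epoxidase step of the pathway.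

Step 7
Reactants: 11 (5S,6R)-2-(acetoxymethyl)-5,6-epoxy-5-[(1S,2E,6E)-1-hydroxy-3,7,11-trimethyldodeca-2,6,10-trien-1-yl]cyclohex-2-ene-1,4-dione
Product: 13 (4R,5R,6R)-2-(acetoxymethyl)-5,6-epoxy-4-hydroxy-5-[(1S,2E,6E)-1-hydroxy-3,7,11-trimethyldodeca-2,6,10-trien-1-yl]cyclohex-2-en-1-one, via boron chelate 12 (not isolated)
Conditions: Et2BOMe, THF–MeOH (4:1), −78 °C; NaBH4, −78 °C; then MeOH co-evaporation
Reagents that add atoms: none
Why: Narasaka–Prasad reduction, in which the diethylboron chelate between the 1'-oxygen and the C4 carbonyl (alkenyl group equatorial) activates that carbonyl only and external hydride attacks axially on the face away from the oxirane to give the syn-1,3-diol, i.e. the 4R alcohol cis to the epoxide; because no hydride, delivered from the 1'-oxygen or external, can reach the oxirane face of C4, the natural 4S centre is reached by inversion in step 8.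

Step 8
Reactants: 13 (4R,5R,6R)-2-(acetoxymethyl)-5,6-epoxy-4-hydroxy-5-[(1S,2E,6E)-1-hydroxy-3,7,11-trimethyldodeca-2,6,10-trien-1-yl]cyclohex-2-en-1-one
Product: 15 (4S,5R,6R)-2-(acetoxymethyl)-5,6-epoxy-4-hydroxy-5-[(1S,2E,6E)-1-hydroxy-3,7,11-trimethyldodeca-2,6,10-trien-1-yl]cyclohex-2-en-1-one, via 4-O-formate 14 (not isolated)
Conditions: HCO2H, PPh3, DIAD, THF, 0 °C → rt; then KHCO3 (cat.), MeOH, 0 °C
Reagents that add atoms: formic acid, O=CO
Why: Mitsunobu inversion, in which the ring allylic 4-hydroxyl on the open oxirane face is activated and displaced by formate from the side-chain face with SN2 inversion (4R → 4S, now trans to the epoxide) in preference to the more shielded acyclic 1'-hydroxyl, after which bicarbonate-catalysed methanolysis removes the formate and spares the primary acetate.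

## Compound list

1 | 4-bromo-2,5-dimethoxybenzaldehyde | O=Cc1cc(OC)c(Br)cc1OC | starting material
2 | (4-bromo-2,5-dimethoxyphenyl)methanol | OCc1cc(OC)c(Br)cc1OC | intermediate
3 | (2E,6E)-farnesol, (2E,6E)-3,7,11-trimethyldodeca-2,6,10-trien-1-ol | OC/C=C(\C)CC/C=C(\C)CCC=C(C)C | starting material
4 | (2E,6E)-farnesal | O=C/C=C(\C)CC/C=C(\C)CCC=C(C)C | intermediate
5 | lithium (4-lithio-2,5-dimethoxyphenyl)methoxide | [Li]OCc1cc(OC)c([Li])cc1OC | intermediate (not isolated)
6 | aryl–Ti(OiPr)3 reagent whose benzylic oxygen also carries Ti(OiPr)3 | CC(C)O[Ti](OC(C)C)(OC(C)C)OCc1cc(OC)c(cc1OC)[Ti](OC(C)C)(OC(C)C)OC(C)C | intermediate (not isolated)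
7 | (1S,2E,6E)-1-[4-(hydroxymethyl)-2,5-dimethoxyphenyl]-3,7,11-trimethyldodeca-2,6,10-trien-1-ol | OCc1cc(OC)c(cc1OC)[C@@H](O)/C=C(\C)CC/C=C(\C)CCC=C(C)C | intermediate
8 | {4-[(1S,2E,6E)-1-hydroxy-3,7,11-trimethyldodeca-2,6,10-trien-1-yl]-2,5-dimethoxyphenyl}methyl acetate | CC(=O)OCc1cc(OC)c(cc1OC)[C@@H](O)/C=C(\C)CC/C=C(\C)CCC=C(C)C | intermediate
9 | 2-(acetoxymethyl)-5-[(1S,2E,6E)-1-hydroxy-3,7,11-trimethyldodeca-2,6,10-trien-1-yl]-1,4-benzoquinone | CC(=O)OCC1=CC(=O)C(=CC1=O)[C@@H](O)/C=C(\C)CC/C=C(\C)CCC=C(C)C | intermediate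
10 | lithium C4-enolate (C4=C5) of 9 carrying a (6R)-tert-butylperoxy group on the future oxirane face, 1'S | CC(=O)OCC1=CC(O[Li])=C([C@@H](O)/C=C(\C)CC/C=C(\C)CCC=C(C)C)[C@@H](OOC(C)(C)C)C1=O | intermediate (not isolated)
11 | (5S,6R)-2-(acetoxymethyl)-5,6-epoxy-5-[(1S,2E,6E)-1-hydroxy-3,7,11-trimethyldodeca-2,6,10-trien-1-yl]cyclohex-2-ene-1,4-dione; oxirane oxygen and side chain on opposite faces, spatially as in the target (the C5 descriptor differs only because C4 is a ketone) | CC(=O)OCC1=CC(=O)[C@@]2([C@@H](O)/C=C(\C)CC/C=C(\C)CCC=C(C)C)O[C@H]2C1=O | intermediate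
12 | 1'-O-diethylboryl derivative of 11, boron coordinated to the C4 carbonyl oxygen | CC(=O)OCC1=CC(=O)[C@@]2([C@@H](OB(CC)CC)/C=C(\C)CC/C=C(\C)CCC=C(C)C)O[C@H]2C1=O | intermediate (not isolated)
13 | (4R,5R,6R)-2-(acetoxymethyl)-5,6-epoxy-4-hydroxy-5-[(1S,2E,6E)-1-hydroxy-3,7,11-trimethyldodeca-2,6,10-trien-1-yl]cyclohex-2-en-1-one; 4-epimer of the target, 4-OH cis to the oxirane | CC(=O)OCC1=C[C@@H](O)[C@@]2([C@@H](O)/C=C(\C)CC/C=C(\C)CCC=C(C)C)O[C@H]2C1=O | intermediate
14 | 4-O-formate of the target (4S,5R,6R,1'S) | CC(=O)OCC1=C[C@H](OC=O)[C@@]2([C@@H](O)/C=C(\C)CC/C=C(\C)CCC=C(C)C)O[C@H]2C1=O | intermediate (not isolated)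
15 | (4S,5R,6R)-2-(acetoxymethyl)-5,6-epoxy-4-hydroxy-5-[(1S,2E,6E)-1-hydroxy-3,7,11-trimethyldodeca-2,6,10-trien-1-yl]cyclohex-2-en-1-one; 4-OH trans to the oxirane and cis to the side chain (CNP0137670.2) | CC(=O)OCC1=C[C@H](O)[C@@]2([C@@H](O)/C=C(\C)CC/C=C(\C)CCC=C(C)C)O[C@H]2C1=O | target

## Step count and risks

Total: 8 steps. Longest linear sequence: 7 steps (steps 1, 3, 4, 5, 6, 7, 8 from compound 1); step 2 is the one-step side branch.

The three steps most likely to fail:

**Step 6 (directed epoxidation of the free quinone).** The peroxide may attack the other double bond, or attack the hydrogen-bonded rotamer from outside on the wrong face, or base may isomerise 9 to the acylhydroquinone. The fallback replaces substrate control by reagent control. It sets out from 9: the sodium alkoxide is formed with NaN(SiMe3)2 in toluene at −78 °C in the presence of diisopropyl tartrate (the enantiomer matched to the 1'S carbinol, found by running both), and trityl hydroperoxide is added, so that a chiral tartrate–alkoxide–peroxide aggregate decides the face. It comes back to the route at 11 and makes no new compound (F0).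

**Step 8 (Mitsunobu on a diol).** The 1'-hydroxyl may be activated as well (SN2' or ionisation), an oxetane may form, or displacement next to the quaternary carbon may be too slow. The fallback delivers the oxygen from a tether instead of from outside. It sets out from 13, which is treated with CO2 and DBU and then with PBu3/DIAD. The two oxygens of 13 lie on opposite ring faces, so a six-membered carbonate can only close by attack of the 1'-O-carbonate on activated C4 from the side-chain face. This inverts C4 and gives the 4,1'-cyclic carbonate of the 4S diol F3. K2CO3 in MeOH at 0 °C then removes the carbonate and the acetate to give the deacetyl triol F4, and Novozym 435 with vinyl acetate re-acetylates the primary hydroxyl only, coming back to the route at 15.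

**Step 3 (asymmetric aryl transfer with an alkoxide-bearing aryltitanium).** The extra titanium alkoxide and the lithium salts may erode the ee. The fallback uses a salt-free arylzinc with the acetate already in place. It sets out from 2, which is acetylated (Ac2O, pyridine) to 4-bromo-2,5-dimethoxybenzyl acetate F1. Borylation with B2(OH)4, Pd(OAc)2/XPhos and KOAc in EtOH gives [4-(acetoxymethyl)-2,5-dimethoxyphenyl]boronic acid F2. Boron–zinc exchange with Et2Zn in toluene gives the aryl(ethyl)zinc, which adds to 4 under amino-alcohol catalysis by the MIB enantiomer that delivers aryl to the Re face ((+)-MIB by analogy with ethyl transfer). This comes back to the route at 8 and bypasses 7.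

## Further compounds

F1 | step 3 | 4-bromo-2,5-dimethoxybenzyl acetate | CC(=O)OCc1cc(OC)c(Br)cc1OC
F2 | step 3 | [4-(acetoxymethyl)-2,5-dimethoxyphenyl]boronic acid | CC(=O)OCc1cc(OC)c(cc1OC)B(O)O
F0 | step 6 | none | none
F3 | step 8 | 4,1'-cyclic carbonate of the (4S,5R,6R,1'S) diol, primary acetate retained | CC(=O)OCC1=C[C@H](OC3=O)[C@@]2([C@@H](O3)/C=C(\C)CC/C=C(\C)CCC=C(C)C)O[C@H]2C1=O
F4 | step 8 | (4S,5R,6R)-5,6-epoxy-4-hydroxy-2-(hydroxymethyl)-5-[(1S,2E,6E)-1-hydroxy-3,7,11-trimethyldodeca-2,6,10-trien-1-yl]cyclohex-2-en-1-one (deacetyl triol) | OCC1=C[C@H](O)[C@@]2([C@@H](O)/C=C(\C)CC/C=C(\C)CCC=C(C)C)O[C@H]2C1=O
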